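**Plan**
- Retrosynthesis: cut C16=C17 (Wittig) and C13–C16 (pinacol) to open ring D; cut the lactone C10–O bond and the C4–C5 bond to unfold ring A into a cycloheptenone; cut C10–C5 and C3–C4 (furan + oxyallyl, (4+3)); cut C5–C6 (enolate alkylation); cut ring C (Diels–Alder).
- Forward: ring C → seven-membered ring plus ring B on the C9 furan → opening of the oxygen bridge → ring A by 7→6 ring contraction → lactone → ring D.
- Enabling feature: in ring A (C10, C1, C2, C3, C4, C5) the quaternary C4 carries the C19 carboxyl next to C5. This is the imprint of a 1,2-shift of C5 from a ring carbonyl C19 onto a C4(Cl)(Me) centre in a cycloheptenone (C19=O, C5=C10). The 1,4-related oxygens on C3 and C10 map onto a furan oxygen bridge.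
- Stereochemistry: C8/C9 from a catalytic enantioselective Diels–Alder of an E-enal; C12 by hydroboration; bridge face (C3) from C9; C4 by axial chlorination syn to the bridge, then inversion in the shift.
- C5/C10 by trans lactonisation; C3 by 3-ketone reduction; C6 by equilibration; C13 by the pinacol tether.

Key step: step 14

Remark: gibberellane numbering (C1–C19) is used for every intermediate, α is the face of the C10 lactone oxygen, and the named starting materials are assumed to be commercially available.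

**Step 1**
Reactants: 1 furfural; 2 tert-butyl 4-oxobutanoate
Product: 3 tert-butyl (E)-3-formyl-4-(furan-2-yl)but-3-enoate
Conditions: pyrrolidine (20 mol %), PhCO2H (20 mol %), toluene, 50 °C, slow addition of 2
Reagents that add atoms: none
Why: amine-catalysed crossed aldol condensation, in which the enamine of the enolisable aldehyde 2 adds to non-enolisable furfural and dehydration should give the conjugated enal as the thermodynamic E isomer (furyl trans to CHO).

**Step 2**
Reactants: 4 but-3-en-2-one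
Product: 5 2-(triisopropylsilyloxy)buta-1,3-diene
Conditions: i-Pr3SiOTf, Et3N, Et2O, 0 °C
Reagents that add atoms: triisopropylsilyl triflate, CC(C)[Si](C(C)C)(C(C)C)OS(=O)(=O)C(F)(F)F
Why: soft enolisation and O-silylation of the enone (silyl triflate and amine) should give the 2-silyloxy diene.

**Step 3**
Reactants: 3 enal; 5 diene
Product: 6 Diels–Alder aldehyde, tert-butyl 2-[1-formyl-6-(furan-2-yl)-4-(triisopropylsilyloxy)cyclohex-3-en-1-yl]acetate (furyl cis to CH2CO2tBu)
Conditions: chiral o-tolyl oxazaborolidinium triflimide (CBS type, 20 mol %), CH2Cl2, −78 → −20 °C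
Reagents that add atoms: none
Why: Lewis-acid-catalysed Diels–Alder reaction with "para" regiochemistry (C12–O para to C8), in which the E geometry of 3 becomes furyl (C9) cis to CH2CO2tBu (C8), the unsubstituted diene termini raise no endo/exo issue and the catalyst enantiomer is chosen to give the C8/C9 absolute configuration shown.

**Step 4**
Reactants: 6 Diels–Alder aldehyde
Product: 7 vinyl cyclohexene (CH=CH2 on C8 in place of CHO)
Conditions: Ph3PCH3Br, KHMDS, THF, 0 °C → rt
Reagents that add atoms: methyltriphenylphosphonium bromide, C[P+](c1ccccc1)(c1ccccc1)c1ccccc1.[Br-]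
Why: Wittig methylenation of the neopentyl aldehyde, with no epimerisable centre and a base-stable silyl enol ether.

**Step 5**
Reactants: 7 vinyl cyclohexene
Product: 9 diol (C16 primary OH, 13β-OH, 12α-OTIPS), via C13,C16-bis(borane) adduct 8 (not isolated)
Conditions: BH3·THF (2.5 equiv), THF, 0 °C → rt; then 3 M NaOH, 30% H2O2, 0 °C
Reagents that add atoms: hydrogen peroxide, OO
Why: hydroboration–oxidation, in which boron adds to the terminal vinyl carbon and to the β-carbon (C13) of the silyl enol ether from the β face, anti to the pseudoaxial CH2CO2tBu on C8, so that 12α-OTIPS and the trans 13β-OH should result.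

**Step 6**
Reactants: 9 diol
Product: 10 bis(benzyl ether) (13-OBn, 16-OBn)
Conditions: NaH, BnBr, Bu4NI (cat.), THF/DMF, 0 °C
Reagents that add atoms: benzyl bromide, BrCc1ccccc1
Why: Williamson etherification of both alkoxides, under which the triisopropylsilyl ether should not migrate and the tert-butyl ester should resist the alkoxide.

**Step 7**
Reactants: 10 bis(benzyl ether); 11 2-bromo-N-methoxy-N-methylacetamide
Product: 13 Weinreb amide (CH2C(O)N(OMe)Me on C6, C7 α, 6-epi), via lithium ester enolate 12 (not isolated)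
Conditions: LDA, THF, −78 °C; then 11, DMPU, −78 → −40 °C
Reagents that add atoms: none
Why: ester enolate alkylation, expected to occur on the enolate face remote from C9 and so to give mainly the 6-epi ester drawn, which is the matched epimer for step 10; C6 is in any case equilibrated in step 19, so either epimer is serviceable.

**Step 8**
Reactants: 13 Weinreb amide
Product: 14 ethyl ketone (C19=O, C4H2, C18H3)
Conditions: EtMgBr, THF, 0 °C; aq. NH4Cl
Reagents that add atoms: ethylmagnesium bromide, CC[Mg]Br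
Why: Grignard addition to a Weinreb amide stops at the chelated tetrahedral intermediate and should give the ketone on work-up without attack on the hindered tert-butyl ester.

**Step 9**
Reactants: 14 ethyl ketone
Product: 16 α-chloro ketone (Cl on C4, both epimers), via lithium ketone enolate 15 (not isolated)
Conditions: LDA, THF, −78 °C; then TsCl, −78 °C
Reagents that add atoms: p-toluenesulfonyl chloride, Cc1ccc(cc1)S(Cl)(=O)=O
Why: kinetic enolate formation on the ethyl side and electrophilic chlorination, where position and configuration of the chloride do not matter because α and α′ chlorides give the same oxyallyl cation.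

**Step 10**
Reactants: 16 α-chloro ketone
Product: 18 cycloadduct (8-oxabicyclo[3.2.1]oct-6-en-3-one fused to rings B and C; O bridge C3–O–C10 on the α face, 5α-H, 4β-Me, C1=C2), via 2-oxidoallyl cation 17 (not isolated)
Conditions: Et3N (3 equiv), CF3CH2OH, 0 °C → rt
Reagents that add atoms: none
Why: intramolecular furan–oxyallyl (4+3) cycloaddition, in which the three-atom tether can span only the bridgehead C10 and an equatorial bond at C5 (H5 syn to the bridge), the furan should react through the rotamer with its C3–H next to H9 (allylic strain) so that the bridge forms cis to C11, and the 6-epi ester sits trans to C19 on the new ring B.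

**Step 11**
Reactants: 18 cycloadduct
Product: 19 dihydro cycloadduct (C1–C2 saturated)
Conditions: H2 (1 atm), 5% Pd/C, pyridine (0.5 equiv), EtOAc, rt
Reagents that add atoms: none
Why: heterogeneous hydrogenation of the strained disubstituted alkene, with pyridine added to suppress benzyl ether hydrogenolysis.

**Step 12**
Reactants: 19 dihydro cycloadduct
Product: 21 4α-chloro-4β-methyl ketone, via lithium C4 enolate 20 (not isolated)
Conditions: LDA, THF, −78 °C; then TsCl, −78 → −40 °C
Reagents that add atoms: p-toluenesulfonyl chloride, Cc1ccc(cc1)S(Cl)(=O)=O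
Why: kinetic deprotonation at the less hindered C4–H (not the ring-fusion C5–H) and enolate chlorination on the exo face syn to the oxygen bridge should give the axial 4α-chloride, the usual facial course for enolates of 8-oxabicyclo[3.2.1]octan-3-ones.

**Step 13**
Reactants: 21 chloro ketone
Product: 23 chloro enone (cyclohept-2-enone with C19=O, C5=C10, 4α-Cl, 4β-Me, 3α-OSiEt3), via C5 silyl enol ether 22 (not isolated)
Conditions: Et3SiOTf (1.3 equiv), Et3N (3 equiv), CH2Cl2, −78 → 0 °C
Reagents that add atoms: triethylsilyl triflate, CC[Si](CC)(CC)OS(=O)(=O)C(F)(F)F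
Why: silyl triflate/amine ring opening of an 8-oxabicyclo[3.2.1]octan-3-one, in which enolisation is possible only toward C5 (axial H5, C4 quaternary) and the silylated bridge oxygen leaves C10 by vinylogous β-elimination, so that the C5 and C10 stereocentres are erased and O3 stays as the silyl ether.

**Step 14**
Reactants: 23 chloro enone
Product: 24 acid (ring A as cyclohex-5(10)-ene with 4α-CO2H = C19, 4β-Me, 3α-OSiEt3)
Conditions: LiOH·H2O (4 equiv), THF/H2O 4:1, 0 °C → rt; then cold 1 M HCl to pH 3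
Reagents that add atoms: lithium hydroxide, [Li+].[OH-]
Why: Proposed new method: hydroxide adds to the C19 carbonyl of the α′-chloro enone and the tetrahedral alkoxide pushes the alkenyl carbon C5 from C19 to C4 with loss of chloride (semibenzilic, quasi-Favorskii mechanism), so that C19 leaves the ring as the carboxylate and the seven-membered ring contracts. The closest known reaction type is the quasi-Favorskii ring contraction of α-halo ketones without α′-hydrogen, for example 2-halo-1-tetralones to indane-1-carboxylic acids (aryl shift) and the α-halo ketones of (4+3) cycloadducts; here the migrating group is a tetrasubstituted alkenyl carbon. No ring is closed by joining two ends: ring A (C10, C1, C2, C3, C4, C5) arises by a 1,2-shift inside the cycloheptenone, with the C4–C5 bond formed and the C19–C5 bond broken. The only new stereocentre is the quaternary C4: C5 enters anti to the departing chloride, so the 4α-chloride set in step 12 is replaced with inversion and C19 ends on the α face with the methyl β. The shift must win over epoxide formation by the C19 alkoxide, dehydrochlorination and retro-aldol cleavage; a cyclopropanone path is excluded (no α′-H), the in-plane C19–C5 bond of the enone is antiperiplanar to a pseudo-equatorial C4–Cl bond, the alkenyl group migrates readily and O3 is silylated.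

**Step 15**
Reactants: 24 acid
Product: 25 3α-hydroxy 19,10-lactone (5β-H, 10α-O, 6-epi ester)
Conditions: p-TsOH·H2O (0.3 equiv), wet CH2Cl2, 0 °C → rt
Reagents that add atoms: none
Why: acid-catalysed lactonisation of a β,γ-unsaturated acid, in which protonation of the tetrasubstituted alkene at C5 and capture of the tertiary C10 cation by the 4α-carboxyl should proceed by anti addition (10α-O, 5β-H, the trans A/B fusion), the triethylsilyl ether being cleaved under the same conditions.

**Step 16**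
Reactants: 25 3α-hydroxy lactone
Product: 26 3-oxo lactone
Conditions: Dess–Martin periodinane, NaHCO3, CH2Cl2, rt
Reagents that add atoms: none
Why: Dess–Martin oxidation of the secondary alcohol removes the wrong C3 configuration, and no enolisable centre lies between the two carbonyl groups.

**Step 17**
Reactants: 26 3-oxo lactone
Product: 27 3β-hydroxy lactone
Conditions: K-Selectride, THF, −78 °C; aq. NH4Cl
Reagents that add atoms: none
Why: hindered trialkylborohydride reduction, in which hydride should add from the equatorial side to give the axial 3β-alcohol as known for 3-oxo gibberellin lactones, while lactone and tert-butyl ester are inert at −78 °C.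

**Step 18**
Reactants: 27 3β-hydroxy lactone
Product: 28 3β-OTBS lactone
Conditions: TBSOTf, 2,6-lutidine, CH2Cl2, −78 → −40 °C
Reagents that add atoms: tert-butyldimethylsilyl triflate, CC(C)(C)[Si](C)(C)OS(=O)(=O)C(F)(F)F
Why: silylation of the hindered axial alcohol with the silyl triflate at low temperature, where the tert-butyl ester should not be cleaved.

**Step 19**
Reactants: 28 3β-OTBS lactone (6-epi)
Product: 29 6β ester (C7 β, natural C6)
Conditions: t-BuOK (0.5 equiv), t-BuOH/THF, 40 °C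
Reagents that add atoms: none
Why: base-mediated epimerisation α to the ester, which should lead to the 6β ester (trans to the C5–C4 bond), the thermodynamic isomer of the gibberellane skeleton.

**Step 20**
Reactants: 29 6β ester
Product: 30 13,16-diol
Conditions: H2 (1 atm), Pd(OH)2/C, EtOAc/EtOH, rt
Reagents that add atoms: none
Why: hydrogenolysis of both benzyl ethers, to which silyl ethers, lactone and tert-butyl ester are stable.

**Step 21**
Reactants: 30 diol
Product: 31 keto aldehyde (C13 ketone, C16 aldehyde)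
Conditions: Dess–Martin periodinane, NaHCO3, CH2Cl2, 0 °C → rt
Reagents that add atoms: none
Why: Dess–Martin oxidation of the primary and the secondary alcohol under buffered, non-basic conditions that should not epimerise C12.

**Step 22**
Reactants: 31 keto aldehyde
Product: 32 ring D diol (13-OH, 16-OH cis, bicyclo[3.2.1]octane)
Conditions: SmI2 (2.5 equiv), THF (0.01 M), −78 °C → rt; aq. NH4Cl
Reagents that add atoms: none
Why: samarium diiodide pinacol cyclisation, in which the aldehyde is reduced first and its ketyl adds to the C13 ketone in a five-membered ring closure; the CH2CHO arm on C8 can reach only the β face of C13, which fixes C13, and samarium chelation should give the cis diol.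

**Step 23**
Reactants: 32 ring D diol
Product: 33 16-ketone (13-OH)
Conditions: Dess–Martin periodinane, NaHCO3, CH2Cl2, rt
Reagents that add atoms: none
Why: Dess–Martin oxidation of the secondary C16 alcohol, the tertiary C13 alcohol being inert.

**Step 24**
Reactants: 33 16-ketone
Product: 34 protected target (16-methylene, 3-OTBS, 12-OTIPS, C7 tert-butyl ester)
Conditions: Ph3PCH3Br, t-BuOK (excess), THF, rt → 50 °C
Reagents that add atoms: methyltriphenylphosphonium bromide, C[P+](c1ccccc1)(c1ccccc1)c1ccccc1.[Br-]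
Why: Wittig methylenation of the α-hydroxy cyclopentanone with excess ylide, as is standard for 16-oxo-17-norgibberellins.

**Step 25**
Reactants: 34 protected target
Product: 36 target CNP0260503.1, via 7-silyl ester 13-O-silyl ether 35 (not isolated)
Conditions: Me3SiOTf, 2,6-lutidine, CH2Cl2, 0 °C; then HF·pyridine, pyridine, THF, 0 °C → rt
Reagents that add atoms: none
Why: silyl triflate and lutidine should cleave the tert-butyl ester to the silyl ester (loss of isobutene) under buffered conditions that spare the 13-hydroxy-16-ene unit, and fluoride then removes all silyl groups.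

**Compound list**
1 | furfural | O=Cc1ccco1 | starting material
2 | tert-butyl 4-oxobutanoate | O=CCCC(=O)OC(C)(C)C | starting material
3 | tert-butyl (E)-3-formyl-4-(furan-2-yl)but-3-enoate | O=C/C(=C/c1ccco1)CC(=O)OC(C)(C)C | intermediate
4 | but-3-en-2-one | C=CC(C)=O | starting material
5 | 2-(triisopropylsilyloxy)buta-1,3-diene | C=CC(=C)O[Si](C(C)C)(C(C)C)C(C)C | intermediate
6 | Diels–Alder aldehyde (C8: CHO and CH2CO2tBu; C9: 2-furyl cis to CH2CO2tBu; C12 silyl enol ether) | O=C[C@]1(CC(=O)OC(C)(C)C)CC=C(O[Si](C(C)C)(C(C)C)C(C)C)C[C@H]1c1ccco1 | intermediate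
7 | vinyl cyclohexene | C=C[C@]1(CC(=O)OC(C)(C)C)CC=C(O[Si](C(C)C)(C(C)C)C(C)C)C[C@H]1c1ccco1 | intermediate
8 | C13,C16-bis(borane) adduct | BCC[C@]1(CC(=O)OC(C)(C)C)C[C@H](B)[C@@H](O[Si](C(C)C)(C(C)C)C(C)C)C[C@H]1c1ccco1 | intermediate
9 | diol (16-OH, 13β-OH, 12α-OTIPS) | OCC[C@]1(CC(=O)OC(C)(C)C)C[C@H](O)[C@@H](O[Si](C(C)C)(C(C)C)C(C)C)C[C@H]1c1ccco1 | intermediate
10 | bis(benzyl ether) | c1ccccc1COCC[C@]1(CC(=O)OC(C)(C)C)C[C@H](OCc2ccccc2)[C@@H](O[Si](C(C)C)(C(C)C)C(C)C)C[C@H]1c1ccco1 | intermediate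
11 | 2-bromo-N-methoxy-N-methylacetamide | CON(C)C(=O)CBr | starting material
12 | lithium ester enolate of 10 | [Li+].c1ccccc1COCC[C@]1(C=C([O-])OC(C)(C)C)C[C@H](OCc2ccccc2)[C@@H](O[Si](C(C)C)(C(C)C)C(C)C)C[C@H]1c1ccco1 | intermediate
13 | Weinreb amide (6-epi) | c1ccccc1COCC[C@]1([C@@H](CC(=O)N(C)OC)C(=O)OC(C)(C)C)C[C@H](OCc2ccccc2)[C@@H](O[Si](C(C)C)(C(C)C)C(C)C)C[C@H]1c1ccco1 | intermediate
14 | ethyl ketone | c1ccccc1COCC[C@]1([C@@H](CC(=O)CC)C(=O)OC(C)(C)C)C[C@H](OCc2ccccc2)[C@@H](O[Si](C(C)C)(C(C)C)C(C)C)C[C@H]1c1ccco1 | intermediate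
15 | lithium ketone enolate of 14 | [Li+].c1ccccc1COCC[C@]1([C@@H](CC([O-])=CC)C(=O)OC(C)(C)C)C[C@H](OCc2ccccc2)[C@@H](O[Si](C(C)C)(C(C)C)C(C)C)C[C@H]1c1ccco1 | intermediate
16 | α-chloro ketone (Cl on C4, both epimers) | c1ccccc1COCC[C@]1([C@@H](CC(=O)C(C)Cl)C(=O)OC(C)(C)C)C[C@H](OCc2ccccc2)[C@@H](O[Si](C(C)C)(C(C)C)C(C)C)C[C@H]1c1ccco1 | intermediate
17 | 2-oxidoallyl cation | c1ccccc1COCC[C@]1([C@@H](C=C([O-])[CH+]C)C(=O)OC(C)(C)C)C[C@H](OCc2ccccc2)[C@@H](O[Si](C(C)C)(C(C)C)C(C)C)C[C@H]1c1ccco1 | intermediate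
18 | (4+3) cycloadduct (α oxygen bridge C3–O–C10, 5α-H, 4β-Me, C1=C2) | c1ccccc1COCC[C@]12C[C@H](OCc3ccccc3)[C@@H](O[Si](C(C)C)(C(C)C)C(C)C)C[C@H]1[C@]13C=C[C@@H](O3)[C@H](C)C(=O)[C@@H]1[C@H]2C(=O)OC(C)(C)C | intermediate
19 | dihydro cycloadduct | c1ccccc1COCC[C@]12C[C@H](OCc3ccccc3)[C@@H](O[Si](C(C)C)(C(C)C)C(C)C)C[C@H]1[C@]13CC[C@@H](O3)[C@H](C)C(=O)[C@@H]1[C@H]2C(=O)OC(C)(C)C | intermediate
20 | lithium C4 enolate of 19 | [Li+].c1ccccc1COCC[C@]12C[C@H](OCc3ccccc3)[C@@H](O[Si](C(C)C)(C(C)C)C(C)C)C[C@H]1[C@]13CC[C@@H](O3)C(C)=C([O-])[C@@H]1[C@H]2C(=O)OC(C)(C)C | intermediate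
21 | 4α-chloro-4β-methyl ketone | c1ccccc1COCC[C@]12C[C@H](OCc3ccccc3)[C@@H](O[Si](C(C)C)(C(C)C)C(C)C)C[C@H]1[C@]13CC[C@@H](O3)[C@@](C)(Cl)C(=O)[C@@H]1[C@H]2C(=O)OC(C)(C)C | intermediate
22 | C5 triethylsilyl enol ether of 21 | c1ccccc1COCC[C@]12C[C@H](OCc3ccccc3)[C@@H](O[Si](C(C)C)(C(C)C)C(C)C)C[C@H]1[C@]13CC[C@@H](O3)[C@@](C)(Cl)C(O[Si](CC)(CC)CC)=C1[C@H]2C(=O)OC(C)(C)C | intermediate
23 | chloro enone (C19=O, C5=C10, 4α-Cl, 4β-Me, 3α-OSiEt3) | c1ccccc1COCC[C@]12C[C@H](OCc3ccccc3)[C@@H](O[Si](C(C)C)(C(C)C)C(C)C)C[C@H]1C3=C([C@H]2C(=O)OC(C)(C)C)C(=O)[C@](C)(Cl)[C@H](O[Si](CC)(CC)CC)CC3 | intermediate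
24 | ring-contracted acid (Δ5(10), 4α-CO2H, 4β-Me, 3α-OSiEt3) | c1ccccc1COCC[C@]12C[C@H](OCc3ccccc3)[C@@H](O[Si](C(C)C)(C(C)C)C(C)C)C[C@H]1C3=C([C@H]2C(=O)OC(C)(C)C)[C@](C)(C(=O)O)[C@H](O[Si](CC)(CC)CC)CC3 | intermediate
25 | 3α-hydroxy 19,10-lactone (6-epi ester) | c1ccccc1COCC[C@]12C[C@H](OCc3ccccc3)[C@@H](O[Si](C(C)C)(C(C)C)C(C)C)C[C@H]1[C@@]13CC[C@@H](O)[C@@](C)(C(=O)O1)[C@H]3[C@H]2C(=O)OC(C)(C)C | intermediate
26 | 3-oxo lactone | c1ccccc1COCC[C@]12C[C@H](OCc3ccccc3)[C@@H](O[Si](C(C)C)(C(C)C)C(C)C)C[C@H]1[C@@]13CCC(=O)[C@@](C)(C(=O)O1)[C@H]3[C@H]2C(=O)OC(C)(C)C | intermediate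
27 | 3β-hydroxy lactone | c1ccccc1COCC[C@]12C[C@H](OCc3ccccc3)[C@@H](O[Si](C(C)C)(C(C)C)C(C)C)C[C@H]1[C@@]13CC[C@H](O)[C@@](C)(C(=O)O1)[C@H]3[C@H]2C(=O)OC(C)(C)C | intermediate
28 | 3β-OTBS lactone (6-epi) | c1ccccc1COCC[C@]12C[C@H](OCc3ccccc3)[C@@H](O[Si](C(C)C)(C(C)C)C(C)C)C[C@H]1[C@@]13CC[C@H](O[Si](C)(C)C(C)(C)C)[C@@](C)(C(=O)O1)[C@H]3[C@H]2C(=O)OC(C)(C)C | intermediate
29 | 6β ester | c1ccccc1COCC[C@]12C[C@H](OCc3ccccc3)[C@@H](O[Si](C(C)C)(C(C)C)C(C)C)C[C@H]1[C@@]13CC[C@H](O[Si](C)(C)C(C)(C)C)[C@@](C)(C(=O)O1)[C@H]3[C@@H]2C(=O)OC(C)(C)C | intermediate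
30 | 13,16-diol | OCC[C@]12C[C@H](O)[C@@H](O[Si](C(C)C)(C(C)C)C(C)C)C[C@H]1[C@@]13CC[C@H](O[Si](C)(C)C(C)(C)C)[C@@](C)(C(=O)O1)[C@H]3[C@@H]2C(=O)OC(C)(C)C | intermediate
31 | keto aldehyde | O=CC[C@]12CC(=O)[C@@H](O[Si](C(C)C)(C(C)C)C(C)C)C[C@H]1[C@@]13CC[C@H](O[Si](C)(C)C(C)(C)C)[C@@](C)(C(=O)O1)[C@H]3[C@@H]2C(=O)OC(C)(C)C | intermediate
32 | ring D diol (13-OH, 16-OH cis) | O[C@@H]1C[C@]23C[C@@]1(O)[C@@H](O[Si](C(C)C)(C(C)C)C(C)C)C[C@H]2[C@@]12CC[C@H](O[Si](C)(C)C(C)(C)C)[C@@](C)(C(=O)O1)[C@H]2[C@@H]3C(=O)OC(C)(C)C | intermediate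
33 | 16-ketone (13-OH) | O=C1C[C@]23C[C@@]1(O)[C@@H](O[Si](C(C)C)(C(C)C)C(C)C)C[C@H]2[C@@]12CC[C@H](O[Si](C)(C)C(C)(C)C)[C@@](C)(C(=O)O1)[C@H]2[C@@H]3C(=O)OC(C)(C)C | intermediate
34 | protected target (3-OTBS, 12-OTIPS, tert-butyl ester) | C=C1C[C@]23C[C@@]1(O)[C@@H](O[Si](C(C)C)(C(C)C)C(C)C)C[C@H]2[C@@]12CC[C@H](O[Si](C)(C)C(C)(C)C)[C@@](C)(C(=O)O1)[C@H]2[C@@H]3C(=O)OC(C)(C)C | intermediate
35 | 7-trimethylsilyl ester 13-O-trimethylsilyl ether | C=C1C[C@]23C[C@@]1(O[Si](C)(C)C)[C@@H](O[Si](C(C)C)(C(C)C)C(C)C)C[C@H]2[C@@]12CC[C@H](O[Si](C)(C)C(C)(C)C)[C@@](C)(C(=O)O1)[C@H]2[C@@H]3C(=O)O[Si](C)(C)C | intermediate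
36 | CNP0260503.1 (3β,12α,13-trihydroxy 19,10-lactone 7-acid) | C=C1C[C@]23C[C@@]1(O)[C@@H](O)C[C@H]2[C@@]12CC[C@H](O)[C@@](C)(C(=O)O1)[C@H]2[C@@H]3C(=O)O | target

**Totals**
Total step count: 25. Longest linear sequence: 24 (steps 1 and 3–25; step 2 is a side branch).

**Steps most likely to fail**

1. Step 14 (proposed new method). The tetrahedral C19 alkoxide may displace the chloride itself (epoxide, then α-hydroxy ketone), or base may cause dehydrochlorination, instead of the alkenyl shift. Fallback, from 23 back to 24 by known reactions: 1,2-reduction of the enone (NaBH4, CeCl3, MeOH, −40 °C) gives the allylic chlorohydrin F1. A silver-promoted semipinacol rearrangement of this halohydrin (AgBF4, 2,6-di-tert-butylpyridine, CH2Cl2, −40 °C), with 1,2-shift of the alkenyl carbon C5 anti to the chloride, gives the ring-contracted aldehyde F2. Pinnick oxidation (NaClO2, NaH2PO4, 2-methyl-2-butene) returns to 24.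

2. Step 10. The oxyallyl cation may be captured by the solvent, or may lose a proton to give an enone, before it reaches the furan; facial selectivity may also be poor. Fallback, from 16 back to 21: a second enolate chlorination (LDA, then TsCl) gives the α,α-dichloro ketone F3. Its chlorine-stabilised oxyallyl cation (Et3N, CF3CH2OH) is longer-lived and should give the chloro cycloadduct F4 with the chloride syn to the bridge. Diimide reduction of the C1=C2 bond (TsNHNH2, NaOAc, DME/H2O, reflux) then gives 21 directly, bypassing 18–20.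

3. Step 15. The tertiary C10 cation may lose H9 and so scramble C9, or may be captured by the C7 ester instead of the C19 acid. Fallback, from 24 back to 25 without a free cation: iodolactonisation (I2, MeCN, 0 °C) gives the 5β-iodo 19,10-lactone F5. Radical deiodination (Bu3SnH, AIBN, benzene, 80 °C) gives the 3α-silyloxy lactone F6, and PPTS in MeOH removes the triethylsilyl group to give 25.

**Further compounds**
F1 | step 14 | allylic chlorohydrin (C19 carbinol, either epimer) | c1ccccc1COCC[C@]12C[C@H](OCc3ccccc3)[C@@H](O[Si](C(C)C)(C(C)C)C(C)C)C[C@H]1C3=C([C@H]2C(=O)OC(C)(C)C)C(O)[C@](C)(Cl)[C@H](O[Si](CC)(CC)CC)CC3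
F2 | step 14 | ring-contracted aldehyde (4α-CHO) | c1ccccc1COCC[C@]12C[C@H](OCc3ccccc3)[C@@H](O[Si](C(C)C)(C(C)C)C(C)C)C[C@H]1C3=C([C@H]2C(=O)OC(C)(C)C)[C@](C)(C=O)[C@H](O[Si](CC)(CC)CC)CC3
F3 | step 10 | α,α-dichloro ketone | c1ccccc1COCC[C@]1([C@@H](CC(=O)C(C)(Cl)Cl)C(=O)OC(C)(C)C)C[C@H](OCc2ccccc2)[C@@H](O[Si](C(C)C)(C(C)C)C(C)C)C[C@H]1c1ccco1
F4 | step 10 | chloro cycloadduct (4α-Cl, 4β-Me, C1=C2) | c1ccccc1COCC[C@]12C[C@H](OCc3ccccc3)[C@@H](O[Si](C(C)C)(C(C)C)C(C)C)C[C@H]1[C@]13C=C[C@@H](O3)[C@@](C)(Cl)C(=O)[C@@H]1[C@H]2C(=O)OC(C)(C)C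
F5 | step 15 | 5β-iodo 19,10-lactone (3α-OSiEt3) | c1ccccc1COCC[C@]12C[C@H](OCc3ccccc3)[C@@H](O[Si](C(C)C)(C(C)C)C(C)C)C[C@H]1[C@@]13CC[C@@H](O[Si](CC)(CC)CC)[C@@](C)(C(=O)O1)[C@@]3(I)[C@H]2C(=O)OC(C)(C)C
F6 | step 15 | 3α-triethylsilyloxy 19,10-lactone | c1ccccc1COCC[C@]12C[C@H](OCc3ccccc3)[C@@H](O[Si](C(C)C)(C(C)C)C(C)C)C[C@H]1[C@@]13CC[C@@H](O[Si](CC)(CC)CC)[C@@](C)(C(=O)O1)[C@H]3[C@H]2C(=O)OC(C)(C)C
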